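**Retrosynthetic overview** (ring numbering used throughout: N1, C2, C3 = decyl-bearing, C4, C5 = decanoyl-bearing, C6)

1. Target 13 ⇐ 1,4-dihydropyridine 12 by dehydrogenation; 12 ⇐ 3,4-dihydropyridine 11 by a proton shift from C5 to N1.
2. The plan rests on the C4–C5 bond of the pyridine ring: it ties the methylene end of the unsaturated imine C4=C3(decyl)–C2=N1 to the acyl-bearing carbon of the N-vinyl ketone N1–C6=C5–C(=O)C9H19. Cutting it opens the only ring to 3-azatriene 10, so the ring is closed at carbon by 6π-electrocyclization.
3. Azatriene 9/10 ⇐ aza-Wittig reaction (N1=C2) of N-vinyl iminophosphorane 8 with 2-decylacrolein 3.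
4. 8 ⇐ primary enaminone 7 ⇐ dimethylamino enaminone 6 ⇐ 2-undecanone 4 + amide acetal 5; 3 ⇐ dodecanal 1 + formaldehyde 2.

Key step: step 5

Remark: the N1=C2 bond is made by an aza-Wittig reaction, not by acid-catalysed condensation of the free enaminone, because the NH2 group of a vinylogous amide is a poor nitrogen nucleophile and its α-carbon would compete. The target is achiral; the one stereocentre that appears in step 5 is racemic and is lost again in the same flask.

**Step 1**
Reactants: 1 dodecanal; 2 formaldehyde
Product: 3 2-methylidenedodecanal (2-decylacrolein)
Conditions: 37% aq. CH2O (1.2 equiv), pyrrolidine (10 mol%), EtCO2H (10 mol%), i-PrOH, 45 °C; product stored cold over BHT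
Reagents that add atoms: none
Why: Pyrrolidine converts the aldehyde into its enamine, which attacks the iminium ion of formaldehyde (Mannich reaction), and the β-amino aldehyde loses the amine by elimination to give the 2-alkylacrolein, with no stereocentre formed.

**Step 2**
Reactants: 4 undecan-2-one; 5 N,N-dimethylformamide dimethyl acetal
Product: 6 (E)-1-(dimethylamino)dodec-1-en-3-one
Conditions: 5 (2 equiv), neat, 105 °C, MeOH distilled off
Reagents that add atoms: none
Why: Condensation of the amide acetal with the methyl group (enaminone formation) should be preferred over attack at the C3 methylene, which would give a more crowded tetrasubstituted push–pull alkene, and the trans enaminone is the thermodynamic isomer.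

**Step 3**
Reactants: 6 (E)-1-(dimethylamino)dodec-1-en-3-one
Product: 7 (Z)-1-aminododec-1-en-3-one
Conditions: NH3 (7 M in MeOH, excess), sealed tube, 40 °C; product kept cold and used promptly
Reagents that add atoms: ammonia, N
Why: Ammonia replaces the dimethylamino group by conjugate addition–elimination on the vinylogous amide (transamination), and the primary enaminone is held in the Z form by an N–H···O=C hydrogen bond.

**Step 4**
Reactants: 7 (Z)-1-aminododec-1-en-3-one
Product: 8 (E)-1-[(triphenylphosphoranylidene)amino]dodec-1-en-3-one
Conditions: PPh3 (1.1 equiv), C2Cl6 (1.1 equiv), Et3N (2.2 equiv), CH2Cl2, 0 °C → rt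
Reagents that add atoms: triphenylphosphine, c1ccc(cc1)P(c1ccccc1)c1ccccc1
Why: Ph3PCl2 formed in the flask phosphorylates the NH2 group and triethylamine removes two equivalents of HCl (Kirsanov reaction in its Appel-type variant, known for primary β-enamino carbonyl compounds); the E alkene is expected because no hydrogen bond to the carbonyl remains.

**Step 5**
Reactants: 8 (E)-1-[(triphenylphosphoranylidene)amino]dodec-1-en-3-one; 3 2-methylidenedodecanal
Product: 12 1-(5-decyl-1,4-dihydropyridin-3-yl)decan-1-one, via trans-imine azatriene 9 (not isolated), via cis-imine azatriene 10 (not isolated), via 3,4-dihydropyridine 11 (not isolated)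
Conditions: toluene (0.05 M), BHT (1 mol%), argon, 25 °C, then 110 °C; Ph3P=O removed by trituration with cold pentane, crude 12 taken on under argon
Reagents that add atoms: none
Why: The P=N bond of 8 adds to the aldehyde carbonyl of 3 and the four-membered oxazaphosphetidine collapses with loss of Ph3P=O (aza-Wittig reaction), giving the N-alkenyl aldimine 9 under neutral, water-free conditions; nitrogen inversion at 110 °C then brings the imine into the cis geometry 10, in which the six π electrons of C4=C3–C2=N1–C6=C5 can adopt the s-cis,s-cis arrangement. Thermal disrotatory 6π-electrocyclization joins the methylene terminus C4 to the acyl-bearing C5 and closes the single six-membered ring at carbon as 3,4-dihydropyridine 11; the closest known reaction type is the aza-Wittig/azatriene electrocyclization route from N-vinyl iminophosphoranes and enals to dihydropyridines and pyridines. The one new stereocentre, C5 (C3 in the name of 11), forms without control as a racemate and is erased when the doubly activated C5–H shifts to nitrogen to give the vinylogous amide 12, which pulls the sequence forward. The step needs only periselectivity for the carbon–carbon closure: the trans enone geometry of 8 keeps the ketone oxygen away from C2, so the reversible oxa-6π closure to a 2H-1,3-oxazine is not open without alkene isomerization, and the substitution pattern cannot vary because N1–C6 exists before the step and the decyl group sits on the central carbon of the enal. A conjugate addition of the α-carbon of 8 to the methylene of 3 followed by intramolecular aza-Wittig closure would end at the same dihydropyridine, so that side path costs no material.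

**Step 6**
Reactants: 12 1-(5-decyl-1,4-dihydropyridin-3-yl)decan-1-one
Product: 13 1-(5-decylpyridin-3-yl)decan-1-one
Conditions: DDQ (1.1 equiv), CH2Cl2, 0 °C → rt; aq. NaHCO3 wash
Reagents that add atoms: none
Why: DDQ takes hydride from C4 of the 1,4-dihydropyridine and the pyridinium ion loses the N–H proton (oxidative aromatization of a Hantzsch-type dihydropyridine), and any 11 that has not tautomerized should be dehydrogenated to the same pyridine.

**Compound list**

1 | dodecanal | CCCCCCCCCCCC=O | starting material
2 | formaldehyde (37% aqueous solution) | C=O | starting material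
3 | 2-methylidenedodecanal (2-decylacrolein) | C=C(CCCCCCCCCC)C=O | intermediate
4 | undecan-2-one | CCCCCCCCCC(C)=O | starting material
5 | N,N-dimethylformamide dimethyl acetal | COC(OC)N(C)C | starting material
6 | (E)-1-(dimethylamino)dodec-1-en-3-one | CN(C)/C=C/C(=O)CCCCCCCCC | intermediate
7 | (Z)-1-aminododec-1-en-3-one | N/C=C\C(=O)CCCCCCCCC | intermediate
8 | (E)-1-[(triphenylphosphoranylidene)amino]dodec-1-en-3-one | CCCCCCCCCC(=O)/C=C/N=P(c1ccccc1)(c1ccccc1)c1ccccc1 | intermediate
9 | (1E)-1-{[(1E)-2-methylidenedodecylidene]amino}dodec-1-en-3-one (3-azatriene, trans imine) | C=C(CCCCCCCCCC)/C=N/C=C/C(=O)CCCCCCCCC | intermediate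
10 | (1E)-1-{[(1Z)-2-methylidenedodecylidene]amino}dodec-1-en-3-one (3-azatriene, cis imine) | C=C(CCCCCCCCCC)/C=N\C=C\C(=O)CCCCCCCCC | intermediate
11 | rac-1-(5-decyl-3,4-dihydropyridin-3-yl)decan-1-one (racemate, one enantiomer drawn) | CCCCCCCCCCC1=CN=C[C@H](C(=O)CCCCCCCCC)C1 | intermediate
12 | 1-(5-decyl-1,4-dihydropyridin-3-yl)decan-1-one | CCCCCCCCCCC1=CNC=C(C(=O)CCCCCCCCC)C1 | intermediate
13 | 1-(5-decylpyridin-3-yl)decan-1-one | CCCCCCCCCCc1cncc(C(=O)CCCCCCCCC)c1 | target

**Step count**

Total steps: 6. Longest linear sequence: 5 steps (steps 2, 3, 4, 5, 6 from undecan-2-one 4); step 1 is the second branch and joins at step 5.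

**Steps most likely to fail**

1. Step 5 (key step). The trans imine may reach the cis geometry too slowly, and the open azatriene may meanwhile be lost to hydrolysis by adventitious water, to [4+2] dimerization of its 2-azadiene unit or to radical polymerization of the 1,1-disubstituted alkene. The fallback makes the same C4–C5 bond by ionic addition instead of pericyclic closure. It sets out from 7 and 3: in AcOH at 70 °C the α-carbon of the enaminone should add to the methylene terminus of the enal (Michael addition) to give rac-(Z)-4-(aminomethylidene)-2-decyl-5-oxotetradecanal F1. Its amino group then condenses with the aldehyde in the same flask, and loss of water leads to 12, where the route continues with step 6. Neither 8 nor the azatriene is needed.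

2. Step 4. The chlorophosphonium reagent may attack the carbonyl oxygen of the vinylogous amide instead of nitrogen, leading to deoxygenative chlorination, and the N-unsubstituted enaminone may self-condense under the basic conditions. The fallback reaches 8 by a Staudinger reaction and sets out from 6. Hydrolysis with 1 M aq. HCl in THF should give (Z)-1-hydroxydodec-1-en-3-one F2, the enol form of 3-oxododecanal. TsCl and Et3N in CH2Cl2 at 0 °C convert it into (E)-3-oxododec-1-en-1-yl 4-methylbenzenesulfonate F3. NaN3 in acetone/H2O at 0 °C replaces the sulfonate by addition–elimination to give (E)-1-azidododec-1-en-3-one F4, which is kept cold and in solution. PPh3 in Et2O at 0 °C → rt then gives 8 with loss of nitrogen, and the route continues with step 5.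

3. Step 2. The unactivated dialkyl ketone may condense sluggishly, and partial reaction at the C3 methylene would give a regioisomeric mixture. The fallback fixes the regiochemistry through the kinetic enolate and sets out from 4. LiN(i-Pr)2 in THF at −78 °C followed by Me3SiCl should give trimethyl(undec-1-en-2-yloxy)silane F5. Its Mukaiyama-type addition to HC(OMe)3 with catalytic Me3SiOTf in CH2Cl2 at −78 °C gives 1,1-dimethoxydodecan-3-one F6. NH3 in MeOH converts this β-keto acetal into 7 with loss of methanol; the route comes back at 7 and bypasses 6.

**Further compounds**

F1 | step 5 | rac-(Z)-4-(aminomethylidene)-2-decyl-5-oxotetradecanal (racemate, one enantiomer drawn) | O=C[C@@H](CCCCCCCCCC)C/C(C(=O)CCCCCCCCC)=C/N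
F2 | step 4 | (Z)-1-hydroxydodec-1-en-3-one (enol form of 3-oxododecanal) | O/C=C\C(=O)CCCCCCCCC
F3 | step 4 | (E)-3-oxododec-1-en-1-yl 4-methylbenzenesulfonate | Cc1ccc(cc1)S(=O)(=O)O/C=C/C(=O)CCCCCCCCC
F4 | step 4 | (E)-1-azidododec-1-en-3-one | [N-]=[N+]=N/C=C/C(=O)CCCCCCCCC
F5 | step 2 | trimethyl(undec-1-en-2-yloxy)silane | C=C(CCCCCCCCC)O[Si](C)(C)C
F6 | step 2 | 1,1-dimethoxydodecan-3-one | COC(OC)CC(=O)CCCCCCCCC
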